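**Plan**

1. Retrosynthetic cuts, in order: the three MOM ethers; the C8–C(CH3)2 bond (back to a 7-O-prenyl ether, aromatic Claisen); the C3=C4 double bond of the dimethylpyran ring D fused to ring B (ring-closing metathesis); the O1–C2 and C3–OH bonds of ring C (Algar–Flynn–Oyamada); the Cα=Cβ bond of a chalcone (Claisen–Schmidt); the O4'–C(CH3)2 and C5'–vinyl bonds of the ring B aldehyde.
2. Forward: a ring A acetophenone (2 steps) and a ring B aldehyde (3 steps) are condensed to the chalcone; ring C closes by oxidative cyclisation; ring D closes by metathesis; the C8 side chain then migrates from O7 to C8; deprotection ends the route.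
3. Both five-carbon units enter as ethers on oxygen (O7 prenyl, O4' 1,1-dimethylallyl) and are written into the skeleton afterwards.
4. Feature that makes the key event possible: on ring B the vinyl carbon on C5' and the O4'–C(CH3)2–CH=CH2 ether are ortho on a rigid benzene ring. The two alkene carbons that become C4 and C3 of ring D are therefore within reach of one ruthenium alkylidene, the quaternary ether carbon favours the folded rotamer, and only a six-membered ring with a cis alkene can form.
5. Metathesis precedes the Claisen step because it turns the heat-labile tertiary allyl aryl ether into a robust 2H-chromene; the trisubstituted prenyl alkene on ring A is spared by the catalyst.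
6. Stereochemistry: the target has no stereocentre; the cis geometry of C3=C4 is imposed by ring D, and the racemic dihydroflavonol formed during ring C closure is oxidised in the same flask.

Key step: step 9

Remark: 3-bromo-4,5-dihydroxybenzaldehyde and tert-butyl 2-methylbut-3-en-2-yl carbonate are taken as purchasable.

**Route**

Step 1
Reactants: 1 2,4,6-trihydroxyacetophenone
Product: 2 1-[2,6-dihydroxy-4-(3-methylbut-2-enyloxy)phenyl]ethanone
Conditions: prenyl bromide (1.05 equiv), K2CO3 (1.1 equiv), acetone, reflux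
Reagents that add atoms: prenyl bromide (1-bromo-3-methylbut-2-ene), CC(C)=CCBr
Why: Williamson etherification; the 4-OH, para to the acetyl group and the only phenol not hydrogen-bonded to the carbonyl, is the most acidic and accessible site, so one equivalent of the bromide should alkylate it selectively on oxygen.

Step 2
Reactants: 2 1-[2,6-dihydroxy-4-(3-methylbut-2-enyloxy)phenyl]ethanone
Product: 3 1-[2-hydroxy-6-(methoxymethoxy)-4-(3-methylbut-2-enyloxy)phenyl]ethanone
Conditions: MOMCl (1.1 equiv), i-Pr2NEt (1.5 equiv), CH2Cl2, 0 °C to rt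
Reagents that add atoms: chloromethyl methyl ether (MOMCl), COCCl
Why: O-alkylation with a chloromethyl ether under amine base; the two chelated ortho hydroxyls are equivalent, and once one is capped the other is locked in a strong hydrogen bond to the carbonyl and should stay free for the later closure of ring C.

Step 3
Reactants: 4 3-bromo-4,5-dihydroxybenzaldehyde
Product: 5 3-ethenyl-4,5-dihydroxybenzaldehyde
Conditions: vinylboronic acid pinacol ester (1.5 equiv), PdCl2(dppf) (5 mol %), K2CO3 (3 equiv), 1,4-dioxane/H2O, 85 °C, argon; dilute aq. HCl work-up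
Reagents that add atoms: vinylboronic acid pinacol ester (4,4,5,5-tetramethyl-2-vinyl-1,3,2-dioxaborolane), C=CB1OC(C)(C)C(C)(C)O1
Why: Suzuki–Miyaura vinylation of the aryl bromide; free phenols are tolerated under aqueous carbonate, the formyl group assists oxidative addition, and any catechol boronate is hydrolysed on acidic work-up.

Step 4
Reactants: 5 3-ethenyl-4,5-dihydroxybenzaldehyde
Product: 6 3-ethenyl-5-hydroxy-4-(2-methylbut-3-en-2-yloxy)benzaldehyde
Conditions: tert-butyl 2-methylbut-3-en-2-yl carbonate (1.3 equiv), Pd(PPh3)4 (3 mol %), 4 Å molecular sieves, THF, 0 °C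
Reagents that add atoms: tert-butyl 2-methylbut-3-en-2-yl carbonate, C=CC(C)(C)OC(=O)OC(C)(C)C
Why: Tsuji–Trost-type decarboxylative allylic etherification; zerovalent palladium ionises the tertiary carbonate, the tert-butoxide released deprotonates the more acidic 4-OH (para to the formyl group), and the phenoxide should add to the more substituted terminus of the 1,1-dimethylallyl complex under kinetic control at 0 °C.

Step 5
Reactants: 6 3-ethenyl-5-hydroxy-4-(2-methylbut-3-en-2-yloxy)benzaldehyde
Product: 7 3-ethenyl-5-(methoxymethoxy)-4-(2-methylbut-3-en-2-yloxy)benzaldehyde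
Conditions: MOMCl (1.5 equiv), i-Pr2NEt (2 equiv), CH2Cl2, 0 °C to rt
Reagents that add atoms: chloromethyl methyl ether (MOMCl), COCCl
Why: methoxymethyl ether formation at the only remaining phenol under basic conditions that leave the acid-labile tertiary allyl ether and the aldehyde untouched.

Step 6
Reactants: 3 1-[2-hydroxy-6-(methoxymethoxy)-4-(3-methylbut-2-enyloxy)phenyl]ethanone; 7 3-ethenyl-5-(methoxymethoxy)-4-(2-methylbut-3-en-2-yloxy)benzaldehyde
Product: 8 (E)-1-[2-hydroxy-6-(methoxymethoxy)-4-(3-methylbut-2-enyloxy)phenyl]-3-[3-ethenyl-5-(methoxymethoxy)-4-(2-methylbut-3-en-2-yloxy)phenyl]prop-2-en-1-one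
Conditions: KOH (aq., 10 equiv), EtOH, 0 °C to rt
Reagents that add atoms: none
Why: Claisen–Schmidt condensation (crossed aldol, then dehydration) of the methyl ketone enolate with the non-enolisable aldehyde; all ethers and isolated alkenes are inert to hydroxide and the trans enone is the thermodynamic product.

Step 7
Reactants: 8 (E)-1-[2-hydroxy-6-(methoxymethoxy)-4-(3-methylbut-2-enyloxy)phenyl]-3-[3-ethenyl-5-(methoxymethoxy)-4-(2-methylbut-3-en-2-yloxy)phenyl]prop-2-en-1-one
Product: 10 3-hydroxy-5-(methoxymethoxy)-7-(3-methylbut-2-enyloxy)-2-[3-ethenyl-5-(methoxymethoxy)-4-(2-methylbut-3-en-2-yloxy)phenyl]-4H-chromen-4-one, via trans-dihydroflavonol 9 (not isolated)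
Conditions: 30% aq. H2O2 (5 equiv), 2 M aq. NaOH (5 equiv), MeOH/THF, 0 °C to rt
Reagents that add atoms: hydrogen peroxide, OO
Why: Algar–Flynn–Oyamada reaction; alkaline hydrogen peroxide attacks only the electron-poor enone double bond, the 2'-phenoxide closes ring C in the six-membered mode to the trans-dihydroflavonol, which is dehydrogenated in the same medium so that no stereocentre remains, and the low temperature is chosen to hold back the competing five-membered (aurone) closure known for 6'-substituted chalcones.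

Step 8
Reactants: 10 3-hydroxy-5-(methoxymethoxy)-7-(3-methylbut-2-enyloxy)-2-[3-ethenyl-5-(methoxymethoxy)-4-(2-methylbut-3-en-2-yloxy)phenyl]-4H-chromen-4-one
Product: 11 3,5-bis(methoxymethoxy)-7-(3-methylbut-2-enyloxy)-2-[3-ethenyl-5-(methoxymethoxy)-4-(2-methylbut-3-en-2-yloxy)phenyl]-4H-chromen-4-one
Conditions: MOMCl (2 equiv), i-Pr2NEt (3 equiv), CH2Cl2, 0 °C to rt
Reagents that add atoms: chloromethyl methyl ether (MOMCl), COCCl
Why: O-alkylation of the acidic 3-hydroxyl (an enol next to the carbonyl) as its methoxymethyl ether, which removes the only protic, chelating site before the metal-catalysed step.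

Step 9
Reactants: 11 3,5-bis(methoxymethoxy)-7-(3-methylbut-2-enyloxy)-2-[3-ethenyl-5-(methoxymethoxy)-4-(2-methylbut-3-en-2-yloxy)phenyl]-4H-chromen-4-one
Product: 12 3,5-bis(methoxymethoxy)-2-[8-(methoxymethoxy)-2,2-dimethyl-2H-chromen-6-yl]-7-(3-methylbut-2-enyloxy)-4H-chromen-4-one
Conditions: second-generation Grubbs catalyst RuCl2(=CHPh)(H2IMes)(PCy3) (5 mol %), CH2Cl2 (0.005 M), 40 °C, argon
Reagents that add atoms: none
Why: Ring-closing olefin metathesis: the ruthenium benzylidene first exchanges onto the unhindered C5' styrene vinyl group, the ring B alkylidene so formed adds in a [2+2] sense to the vinyl group of the O4' 1,1-dimethylallyl ether, and cycloreversion of the ruthenacyclobutane forms the C3=C4 bond of the pyran with loss of ethene, which makes the closure irreversible. The closest known reaction type is the ring-closing metathesis of ortho-vinylaryl allyl ethers to 2H-chromenes. The six-membered pyran (ring D) closes by intramolecular alkylidene transfer between two alkene carbons held ortho on ring B, and the ring size allows only the cis alkene. No stereocentre is formed. The step needs site selectivity for the two monosubstituted alkenes of ring B over the trisubstituted 7-O-prenyl alkene and over intermolecular metathesis; the ortho relation and the quaternary O–C(CH3)2 carbon keep the reacting carbons close, the prenyl alkene is trisubstituted and too remote for any ring closure, the C2=C3 bond of ring C is tetrasubstituted and electron-poor, and high dilution suppresses dimerisation.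

Step 10
Reactants: 12 3,5-bis(methoxymethoxy)-2-[8-(methoxymethoxy)-2,2-dimethyl-2H-chromen-6-yl]-7-(3-methylbut-2-enyloxy)-4H-chromen-4-one
Product: 13 7-hydroxy-3,5-bis(methoxymethoxy)-2-[8-(methoxymethoxy)-2,2-dimethyl-2H-chromen-6-yl]-8-(2-methylbut-3-en-2-yl)-4H-chromen-4-one
Conditions: N,N-diethylaniline, 185 °C, sealed tube, argon
Reagents that add atoms: none
Why: aromatic Claisen rearrangement, a [3,3]-sigmatropic shift of the 7-O-prenyl ether with allyl inversion followed by tautomerisation to the phenol; C8 should be preferred over C6 because the C7–C8 bond of a chromen-4-one has the higher double-bond character and C6 is shielded by the 5-OMOM group, while the chromene and the MOM ethers are thermally stable in the basic solvent.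

Step 11
Reactants: 13 7-hydroxy-3,5-bis(methoxymethoxy)-2-[8-(methoxymethoxy)-2,2-dimethyl-2H-chromen-6-yl]-8-(2-methylbut-3-en-2-yl)-4H-chromen-4-one
Product: 14 Broussonol A, 3,5,7-trihydroxy-2-(8-hydroxy-2,2-dimethyl-2H-chromen-6-yl)-8-(2-methylbut-3-en-2-yl)-4H-chromen-4-one
Conditions: 3 M aq. HCl, MeOH, 45 °C
Reagents that add atoms: none
Why: acid-catalysed acetal methanolysis of the three methoxymethyl ethers (those on O3 and O5 are activated by the neighbouring carbonyl); dilute acid at moderate temperature should spare the chromene and the 1,1-dimethylallyl group next to the free 7-OH.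

**Compound list**

1 | 2,4,6-trihydroxyacetophenone | CC(=O)c1c(O)cc(O)cc1O | starting material
2 | 1-[2,6-dihydroxy-4-(3-methylbut-2-enyloxy)phenyl]ethanone | CC(=O)c1c(O)cc(OCC=C(C)C)cc1O | intermediate
3 | 1-[2-hydroxy-6-(methoxymethoxy)-4-(3-methylbut-2-enyloxy)phenyl]ethanone | CC(=O)c1c(O)cc(OCC=C(C)C)cc1OCOC | intermediate
4 | 3-bromo-4,5-dihydroxybenzaldehyde | O=Cc1cc(O)c(O)c(Br)c1 | starting material
5 | 3-ethenyl-4,5-dihydroxybenzaldehyde | O=Cc1cc(O)c(O)c(C=C)c1 | intermediate
6 | 3-ethenyl-5-hydroxy-4-(2-methylbut-3-en-2-yloxy)benzaldehyde | O=Cc1cc(O)c(OC(C)(C)C=C)c(C=C)c1 | intermediate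
7 | 3-ethenyl-5-(methoxymethoxy)-4-(2-methylbut-3-en-2-yloxy)benzaldehyde | O=Cc1cc(OCOC)c(OC(C)(C)C=C)c(C=C)c1 | intermediate
8 | (E)-1-[2-hydroxy-6-(methoxymethoxy)-4-(3-methylbut-2-enyloxy)phenyl]-3-[3-ethenyl-5-(methoxymethoxy)-4-(2-methylbut-3-en-2-yloxy)phenyl]prop-2-en-1-one | O=C(/C=C/c1cc(OCOC)c(OC(C)(C)C=C)c(C=C)c1)c1c(O)cc(OCC=C(C)C)cc1OCOC | intermediate
9 | (2R*,3R*)-3-hydroxy-5-(methoxymethoxy)-7-(3-methylbut-2-enyloxy)-2-[3-ethenyl-5-(methoxymethoxy)-4-(2-methylbut-3-en-2-yloxy)phenyl]chroman-4-one (trans-dihydroflavonol, racemic, one enantiomer drawn) | O[C@@H]1[C@@H](c2cc(OCOC)c(OC(C)(C)C=C)c(C=C)c2)Oc2cc(OCC=C(C)C)cc(OCOC)c2C1=O | intermediate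
10 | 3-hydroxy-5-(methoxymethoxy)-7-(3-methylbut-2-enyloxy)-2-[3-ethenyl-5-(methoxymethoxy)-4-(2-methylbut-3-en-2-yloxy)phenyl]-4H-chromen-4-one | O=c1c(O)c(-c2cc(OCOC)c(OC(C)(C)C=C)c(C=C)c2)oc2cc(OCC=C(C)C)cc(OCOC)c12 | intermediate
11 | 3,5-bis(methoxymethoxy)-7-(3-methylbut-2-enyloxy)-2-[3-ethenyl-5-(methoxymethoxy)-4-(2-methylbut-3-en-2-yloxy)phenyl]-4H-chromen-4-one | O=c1c(OCOC)c(-c2cc(OCOC)c(OC(C)(C)C=C)c(C=C)c2)oc2cc(OCC=C(C)C)cc(OCOC)c12 | intermediate
12 | 3,5-bis(methoxymethoxy)-2-[8-(methoxymethoxy)-2,2-dimethyl-2H-chromen-6-yl]-7-(3-methylbut-2-enyloxy)-4H-chromen-4-one | O=c1c(OCOC)c(-c2cc(OCOC)c3c(c2)C=CC(C)(C)O3)oc2cc(OCC=C(C)C)cc(OCOC)c12 | intermediate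
13 | 7-hydroxy-3,5-bis(methoxymethoxy)-2-[8-(methoxymethoxy)-2,2-dimethyl-2H-chromen-6-yl]-8-(2-methylbut-3-en-2-yl)-4H-chromen-4-one | C=CC(C)(C)c1c(O)cc(OCOC)c2c(=O)c(OCOC)c(-c3cc(OCOC)c4c(c3)C=CC(C)(C)O4)oc12 | intermediate
14 | Broussonol A | C=CC(C)(C)c1c(O)cc(O)c2c(=O)c(O)c(-c3cc(O)c4c(c3)C=CC(C)(C)O4)oc12 | target

**Step count and risks**

Total step count: 11. Longest linear sequence: 9 steps (steps 3 to 11, from 4); the ring A branch (steps 1 and 2) joins at step 6.

Steps most likely to fail:

Step 4. The phenoxide may add to the unsubstituted terminus of the allyl complex, the tertiary ether may be re-ionised by zerovalent palladium and drift to the linear prenyl ether, or the 3-OH may be alkylated instead of the 4-OH. The fallback sets out from 5. Copper-catalysed propargylic etherification with 3-chloro-3-methylbut-1-yne (CuCl2·2H2O (cat.), DBU, MeCN, 0 °C), in which the more acidic phenoxide adds to the tertiary carbon of a copper allenylidene, should give 3-ethenyl-5-hydroxy-4-(2-methylbut-3-yn-2-yloxy)benzaldehyde F1. Semi-hydrogenation of the terminal alkyne over Pd/CaCO3 poisoned with Pb(OAc)2 (Lindlar catalyst) with quinoline under H2 (1 atm) in EtOAc, stopped after one equivalent of hydrogen so that the styrene is not reduced, comes back to the route at 6.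

Step 7. Ring closure may take the five-membered course, by attack of the phenoxide at the α-carbon of the oxidised enone, which the 6'-substituent favours and which ends in an aurone; the oxidation may also stall. The fallback sets out from 8 and separates ring closure from oxygenation. Oxa-Michael cyclisation (NaOAc, EtOH, reflux) should give racemic 5-(methoxymethoxy)-7-(3-methylbut-2-enyloxy)-2-[3-ethenyl-5-(methoxymethoxy)-4-(2-methylbut-3-en-2-yloxy)phenyl]chroman-4-one F2. Dehydrogenation with IBX in DMSO at 70 °C should give 5-(methoxymethoxy)-7-(3-methylbut-2-enyloxy)-2-[3-ethenyl-5-(methoxymethoxy)-4-(2-methylbut-3-en-2-yloxy)phenyl]-4H-chromen-4-one F3. Lithiation at C3 with LiN(i-Pr)2 in THF at −78 °C, quench with B(OMe)3 and oxidation of the boronate with NaBO3·4H2O then comes back to the route at 10.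

Step 10. The prenyl group may migrate to C6 instead of C8, or the ortho-(1,1-dimethylallyl)phenol may react further at 185 °C (closure of the 7-OH onto the alkene, loss of the side chain). The fallback sets out from 3 and moves the rearrangement to the acetophenone. There the chelated 2-OH fixes the bond pattern so that the group should migrate to C3, between the two oxygens, and the carbon–carbon bond is formed on a small, robust compound.
- Heating 3 in N,N-diethylaniline at 185 °C should give 1-[2,4-dihydroxy-6-(methoxymethoxy)-3-(2-methylbut-3-en-2-yl)phenyl]ethanone F4.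
- MOMCl and i-Pr2NEt, which should cap only the unchelated 4-OH, lead to 1-[2-hydroxy-4,6-bis(methoxymethoxy)-3-(2-methylbut-3-en-2-yl)phenyl]ethanone F5.
- Claisen–Schmidt condensation with 7 (KOH, EtOH) should give (E)-1-[2-hydroxy-4,6-bis(methoxymethoxy)-3-(2-methylbut-3-en-2-yl)phenyl]-3-[3-ethenyl-5-(methoxymethoxy)-4-(2-methylbut-3-en-2-yloxy)phenyl]prop-2-en-1-one F6.
- Alkaline H2O2 should convert it into 3-hydroxy-5,7-bis(methoxymethoxy)-8-(2-methylbut-3-en-2-yl)-2-[3-ethenyl-5-(methoxymethoxy)-4-(2-methylbut-3-en-2-yloxy)phenyl]-4H-chromen-4-one F7.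
- MOMCl and i-Pr2NEt give 3,5,7-tris(methoxymethoxy)-8-(2-methylbut-3-en-2-yl)-2-[3-ethenyl-5-(methoxymethoxy)-4-(2-methylbut-3-en-2-yloxy)phenyl]-4H-chromen-4-one F8.
- Ring-closing metathesis with the second-generation Grubbs catalyst, in which the hindered C8 vinyl group is remote from ring B and should stay out, gives 3,5,7-tris(methoxymethoxy)-2-[8-(methoxymethoxy)-2,2-dimethyl-2H-chromen-6-yl]-8-(2-methylbut-3-en-2-yl)-4H-chromen-4-one F9.
- 3 M aq. HCl in MeOH at 45 °C then comes back to the route at 14.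

Further compounds
F1 | step 4 | 3-ethenyl-5-hydroxy-4-(2-methylbut-3-yn-2-yloxy)benzaldehyde | O=Cc1cc(O)c(OC(C)(C)C#C)c(C=C)c1
F2 | step 7 | racemic 5-(methoxymethoxy)-7-(3-methylbut-2-enyloxy)-2-[3-ethenyl-5-(methoxymethoxy)-4-(2-methylbut-3-en-2-yloxy)phenyl]chroman-4-one | O=C1CC(c2cc(OCOC)c(OC(C)(C)C=C)c(C=C)c2)Oc2cc(OCC=C(C)C)cc(OCOC)c21
F3 | step 7 | 5-(methoxymethoxy)-7-(3-methylbut-2-enyloxy)-2-[3-ethenyl-5-(methoxymethoxy)-4-(2-methylbut-3-en-2-yloxy)phenyl]-4H-chromen-4-one | O=c1cc(-c2cc(OCOC)c(OC(C)(C)C=C)c(C=C)c2)oc2cc(OCC=C(C)C)cc(OCOC)c12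
F4 | step 10 | 1-[2,4-dihydroxy-6-(methoxymethoxy)-3-(2-methylbut-3-en-2-yl)phenyl]ethanone | CC(=O)c1c(O)c(C(C)(C)C=C)c(O)cc1OCOC
F5 | step 10 | 1-[2-hydroxy-4,6-bis(methoxymethoxy)-3-(2-methylbut-3-en-2-yl)phenyl]ethanone | CC(=O)c1c(O)c(C(C)(C)C=C)c(OCOC)cc1OCOC
F6 | step 10 | (E)-1-[2-hydroxy-4,6-bis(methoxymethoxy)-3-(2-methylbut-3-en-2-yl)phenyl]-3-[3-ethenyl-5-(methoxymethoxy)-4-(2-methylbut-3-en-2-yloxy)phenyl]prop-2-en-1-one | O=C(/C=C/c1cc(OCOC)c(OC(C)(C)C=C)c(C=C)c1)c1c(O)c(C(C)(C)C=C)c(OCOC)cc1OCOC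
F7 | step 10 | 3-hydroxy-5,7-bis(methoxymethoxy)-8-(2-methylbut-3-en-2-yl)-2-[3-ethenyl-5-(methoxymethoxy)-4-(2-methylbut-3-en-2-yloxy)phenyl]-4H-chromen-4-one | O=c1c(O)c(-c2cc(OCOC)c(OC(C)(C)C=C)c(C=C)c2)oc2c(C(C)(C)C=C)c(OCOC)cc(OCOC)c12
F8 | step 10 | 3,5,7-tris(methoxymethoxy)-8-(2-methylbut-3-en-2-yl)-2-[3-ethenyl-5-(methoxymethoxy)-4-(2-methylbut-3-en-2-yloxy)phenyl]-4H-chromen-4-one | O=c1c(OCOC)c(-c2cc(OCOC)c(OC(C)(C)C=C)c(C=C)c2)oc2c(C(C)(C)C=C)c(OCOC)cc(OCOC)c12
F9 | step 10 | 3,5,7-tris(methoxymethoxy)-2-[8-(methoxymethoxy)-2,2-dimethyl-2H-chromen-6-yl]-8-(2-methylbut-3-en-2-yl)-4H-chromen-4-one | O=c1c(OCOC)c(-c2cc(OCOC)c3c(c2)C=CC(C)(C)O3)oc2c(C(C)(C)C=C)c(OCOC)cc(OCOC)c12
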